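It was the slowness of the oak run that I read first, among the two earlier runs and the four flasks asked about:

| setting | oak | alder | east | south-west | north | south-east |
|---|---|---|---|---|---|---|
| starting material | 0.10 M | 0.10 M | 0.10 M | 0.10 M | 0.10 M | 0.10 M |
| free catalyst | 0.074 mol% | 0.37 mol% | 0.3 mol% | 0.06 mol% | 0.12 mol% | 0.22 mol% |
| temperature | 85 °C | 96 °C | 90 °C | 90 °C | 90 °C | 90 °C |
| remark | run made earlier | run made earlier |  |  |  |  |
| time |  |  | 20 min | 20 min | 20 min | 20 min |

- oak (time / min: target / %): 1.33: 3.4; 3.00: 8.2; 4.00: 10.9; 6.00: 15.1; 8.00: 19.1; 10.0: 22.5
- alder (time / min: target / %): 1.33: 34.3; 3.00: 57.2; 4.00: 61.5; 6.00: 58.3; 8.00: 50.2; 10.0: 44.7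

(readings scatter by 0.3 percentage points)

- the numbers in the tables scatter by 0.3 percentage points (one standard deviation)
- on the list of suspects stand: catalyst intermediate A <-> catalyst intermediate B; target <-> isomer of the product; starting material + free catalyst <-> catalyst intermediate A; catalyst intermediate B -> free catalyst + target

1. the flasks by amount of target, in percent of the starting material charged, highest first, at 20 min (east / south-west / north / south-east)
2. the same order at 2.0 min (east / south-west / north / south-east)
3. the amount of target, in percent of the starting material charged of the flask you put first, at 20 min
4. the amount of target, in percent of the starting material charged of the flask you put last, at 20 min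

Oak's target climbed almost in a line, so I divided an early reading, as a fraction of the charge, by loading and time. That gave 36.9 min⁻¹ for oak at 85 °C and 69.7 min⁻¹ for alder at 96 °C, and a straight line in the logarithm gave 49.3 min⁻¹ at 90 °C. I called this the turnover pace (turnover frequency): target made per catalyst charged per minute. One over pace times loading is the clearing time, in which the catalyst would pass the charge through. For alder it came to 3.88 min, and alder's readings peaked at 4.00 min, at 61.5%.

At 90 °C the clearing times were 33.8 min for south-west, 16.9 min for north, 9.22 min for south-east and 6.76 min for east. So I expected south-west still to be climbing at 20 min and north's clearing time to fall just inside that time, and as alder's readings fell after its peak, I put north first and south-west last.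

I bracketed north roughly, with alder's peak reading as an upper mark and as a lower mark the floor of 33.1% that alder's falling readings suggest, both estimates taken from another temperature. South-west's line gave a ceiling of 59.2%. Oak's last reading kept 82.3% of its own line, which as an estimate tightened that ceiling to 48.7%, and I took oak's 22.5%, read at another loading, temperature and time, as a rough lower mark for south-west.

The forecast gave south-east > east > north > south-west at 20 min, noting “East and south-east are nearly tied”, with 46% (42% to 51%) for its first flask and 30% (26% to 35%) for its last, and east > south-east > north > south-west at 2.0 min. Both numbers lay between the marks I had set for my first and last flasks, but its first flask was south-east and mine was north.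

The flasks gave north > south-east > east > south-west, from 44.1% to 31.1%, and east > south-east > north > south-west at 2.0 min.

    catalyst intermediate A ⇌ catalyst intermediate B (K = 3.00, k = 4.90 s⁻¹, Ea = 81.0 kJ mol⁻¹, ΔH = 9.00 kJ mol⁻¹)
    target ⇌ isomer of the product (K = 2.30, k = 0.00150 s⁻¹, Ea = 118 kJ mol⁻¹, ΔH = −44.0 kJ mol⁻¹)
    starting material + free catalyst ⇌ catalyst intermediate A (K = 26.0 L mol⁻¹, k = 41.0 L mol⁻¹ s⁻¹, Ea = 63.0 kJ mol⁻¹, ΔH = −32.0 kJ mol⁻¹)
    catalyst intermediate B → free catalyst + target (k = 2.80 s⁻¹, Ea = 81.0 kJ mol⁻¹)
    (constants at 90 °C)

Taking away the passing of target into isomer of the product turns the order, and north then holds 89.5% instead of 44.1%, while south-east, with its clearing time of 9.22 min, fell from 56.2% at 10.0 min to 42.2% at 20.0 min. South-west had used 58.4% of its starting material, beside the ceiling of 59.2% that its line gave. Kept at 65 °C, that flask has on the same line a ceiling of 14.0%, and it held 10.0% of target.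

(The data stem from a simulated flask with constants of no real substance, noise included.)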